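A millimolar of G costs a millimolar of Q, so the south run can be bracketed at the blackboard before anyone fits anything.

| setting | west | south-east | south-west | south |
|---|---|---|---|---|
| Z | 100 mM | 50.0 mM | 200 mM | 650 mM |
| Q | 150 mM | 100 mM | 150 mM | 150 mM |
| time |  |  |  | 32 h |

- west run (time / h: [G] / mM): 6.4: 22.9; 13: 39.5; 19: 47.7; 26: 52.1; 32: 52.2
- south-east run (time / h: [G] / mM): 6.4: 8.2; 13: 15.6; 19: 18.5; 26: 23.4; 32: 23.1
- south-west run (time / h: [G] / mM): 6.4: 45.0; 13: 79.5; 19: 92.1; 26: 99.4; 32: 102.5

(scatter of a reading: 0.8 mM)

1. how the opening rate goes with [Q] round the charge of the west run: the exponent of the rate at two percent of Z gone to G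
2. how the opening rate goes with [Z] round the charge of the west run: the exponent of the rate at two percent of Z gone to G (one fixed amount of G, the same in the runs compared)
3. G in the south run at 32 h, as a share of the Z charged

- Overall: Z + Q -> G.
- Constant volume, constant temperature.
- An order is taken over about fifteen percent of the charge, up and down.

From above: Q is the limiting reagent of the south run, so G there cannot pass 150 mM, which is 23.1% of its Z. From below: the south-west run, with the same c(Q) and less Z, read 102.5 mM at 32 h, and it made more G than the west run. We take that amount as a first floor, 15.8% of the south Z.

To tighten the floor, note that the west run read 52.2% of its Z at 32 h, a reading and not a proven plateau. We call that share times c(Z) the offer, which for the south run is 339 mM, more than its Q. The offer over the Q charge, the demand ratio, is 2.26 for the south run; we read a value above one as Q stopping the flask, and a value below one as Z stopping it.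

The south-west run read 51.2% of its Z at 32 h, with c(Q) down to 47.5 mM. Below that we assume, as our own pessimistic step, that the share falls in proportion to c(Q). The remaining offer then leaves 0.325 mM of Q, and the floor rises to 23.0%.

The forecast gave 21.5%, with exponents 0.8 in Q and 1.05 in Z, holding that the south run “should consume most of the Q”. Its value lies above the first floor but below our tightened one.

The simulation gives 23.1%, with exponents 0.48 and 0.69.

    Z → E (0.06768 /h)
    E + Q → G (3.924 /M/h)
    E → X (0.1937 /h)
    Z → Ze (0.03020 /h)
    Z + Q + G → 2 G (4.644 /M²/h)

The step in which G helps Z and Q on to more G makes no difference to that south value. With a demand ratio of 2.26, the south run comes to 23.1% against its cap of 23.1%. In the south-west run the demand ratio is 0.696, below one, and there G came to half of the Z charged at 25.7 h.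

The readings were computed with made-up constants.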